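## Retrosynthetic overview
1. The 3-bromooxane is made last, by ring expansion of a 2-(1-hydroxy-1-methylalkyl)oxolane through a bicyclic oxonium ion. This step sets C–Br and moves the ring C–O bond.
2. The oxolane comes from 5-exo opening of a Shi epoxide by a tertiary allylic alcohol. That carbinol comes from lithiation–borylation (1,2-metallate shift) of (R)-but-3-en-2-yl carbamate with a primary boronic ester.
3. The E-trisubstituted alkene comes from a B-alkyl Suzuki coupling of a 2-vinyl-7-oxanorbornane with (E)-5-bromo-2-iodopent-2-ene.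
4. The 7-oxanorbornane comes from Lewis acid closure of the asymmetric homoaldol adduct of crotyl carbamate and hexane-2,5-dione.
5. Ring order: the oxabicycle first (both of its rings in one step), the oxolane second, the oxane last by expansion of the oxolane.

Assumption: 5-bromopent-2-yne, (R)-but-3-en-2-ol and (+)-sparteine are taken as purchasable, and the carbamoyl, pinacolboryl and 9-BBN groups count as auxiliary groups.

## Route

Step 1
Reactants: 1 (E)-but-2-en-1-ol
Product: 2 (E)-but-2-en-1-yl N,N-diisopropylcarbamate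
Conditions: NaH, THF, 0 °C; iPr2NCOCl, 65 °C
Reagents that add atoms: N,N-diisopropylcarbamoyl chloride, CC(C)N(C(C)C)C(Cl)=O
Why: O-carbamoylation of the alkoxide (acyl substitution) installs the directing group that later leaves; no stereocentre is formed.

Step 2
Reactants: 2 (E)-but-2-en-1-yl N,N-diisopropylcarbamate; 3 hexane-2,5-dione
Product: 6 (1Z,3R,4S)-4-hydroxy-3,4-dimethyl-7-oxooct-1-en-1-yl N,N-diisopropylcarbamate, via lithiated crotyl carbamate 4 (not isolated), via allyltitanium reagent 5 (not isolated)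
Conditions: n-BuLi, (+)-sparteine, pentane/cyclohexane, −70 °C (crystallisation, 3 h); Ti(OiPr)4, −70 °C; 3 (3 equiv), −70 → 0 °C; 2 M HCl
Reagents that add atoms: none
Why: Hoppe asymmetric homoaldol reaction: the sparteine-bound lithium compound is enriched by crystallisation and transmetallated with inversion, and the allyltitanium then adds through its γ-carbon in a closed chair (crotyl methyl and the larger ketone residue equatorial), which sets C-3 (R) and C-4 (S) anti and gives the Z enol carbamate, the minor C-4 epimer being removed by chromatography.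

Step 3
Reactants: 6 (1Z,3R,4S)-4-hydroxy-3,4-dimethyl-7-oxooct-1-en-1-yl N,N-diisopropylcarbamate
Product: 8 (1R,2R,3R,4S)-1,3,4-trimethyl-7-oxabicyclo[2.2.1]heptane-2-carbaldehyde (formyl endo; 3-methyl exo), via oxocarbenium ion 7 (not isolated)
Conditions: BF3·OEt2 (1.5 equiv), CH2Cl2, −78 → 0 °C; aq NaHCO3
Reagents that add atoms: none
Why: Intramolecular variant of the Lewis acid condensation of 4-hydroxy-1-alkenyl carbamates with carbonyl compounds (Mukaiyama-aldol/Prins-type closure): the hemiketal ionises to the five-membered oxocarbenium ion, the tether reaches it from one face only (which fixes C-1 relative to C-4), and allylic 1,3-strain in the Z enol carbamate holds the C-3 hydrogen in the alkene plane so that the formyl carbon ends endo and trans to the exo methyl.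

Step 4
Reactants: 8 (1R,2R,3R,4S)-1,3,4-trimethyl-7-oxabicyclo[2.2.1]heptane-2-carbaldehyde
Product: 9 (1R,2R,3R,4S)-2-ethenyl-1,3,4-trimethyl-7-oxabicyclo[2.2.1]heptane
Conditions: MePPh3Br, KOt-Bu, THF, 0 °C; 8, −78 → 0 °C
Reagents that add atoms: methyltriphenylphosphonium bromide, C[P+](c1ccccc1)(c1ccccc1)c1ccccc1.[Br-]
Why: Wittig methylenation with the non-stabilised ylide at low temperature is faster than enolisation or β-elimination, so the endo configuration at C-2 is kept.

Step 5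
Reactants: 10 5-bromopent-2-yne
Product: 12 (2E)-5-bromo-2-iodopent-2-ene, via alkenylzirconocene 11 (not isolated)
Conditions: Cp2Zr(H)Cl (1.6 equiv), THF, 40 °C; I2, −20 °C
Reagents that add atoms: iodine, II
Why: Syn hydrozirconation followed by iodinolysis with retention gives the E iodide, because excess Cp2Zr(H)Cl equilibrates the regioisomers toward zirconium next to the methyl group (about 9:1, minor isomer removed).

Step 6
Reactants: 9 (1R,2R,3R,4S)-2-ethenyl-1,3,4-trimethyl-7-oxabicyclo[2.2.1]heptane; 12 (2E)-5-bromo-2-iodopent-2-ene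
Product: 14 (1R,2R,3R,4S)-2-[(3E)-6-bromo-3-methylhex-3-en-1-yl]-1,3,4-trimethyl-7-oxabicyclo[2.2.1]heptane, via B-alkyl-9-BBN 13 (not isolated)
Conditions: 9-BBN-H, THF, rt; then 12, Pd(dppf)Cl2 (5 mol %), AsPh3, Cs2CO3, DMF/H2O, rt
Reagents that add atoms: none
Why: Anti-Markovnikov hydroboration and B-alkyl Suzuki–Miyaura coupling keep the alkene geometry, and the primary alkyl bromide does not add to zerovalent palladium under these conditions.

Step 7
Reactants: 14 (1R,2R,3R,4S)-2-[(3E)-6-bromo-3-methylhex-3-en-1-yl]-1,3,4-trimethyl-7-oxabicyclo[2.2.1]heptane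
Product: 15 2-{(3E)-4-methyl-6-[(1R,2R,3R,4S)-1,3,4-trimethyl-7-oxabicyclo[2.2.1]heptan-2-yl]hex-3-en-1-yl}-4,4,5,5-tetramethyl-1,3,2-dioxaborolane
Conditions: B2pin2, CuI (10 mol %), PPh3, LiOMe, DMF, rt
Reagents that add atoms: bis(pinacolato)diboron, CC1(C)OB(OC1(C)C)B1OC(C)(C)C(C)(C)O1
Why: Copper-catalysed borylation of a primary alkyl bromide leaves the trisubstituted alkene and the ether bridge untouched.

Step 8
Reactants: 16 (R)-but-3-en-2-ol
Product: 17 (R)-but-3-en-2-yl N,N-diisopropylcarbamate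
Conditions: NaH, THF, 0 °C; iPr2NCOCl, 65 °C
Reagents that add atoms: N,N-diisopropylcarbamoyl chloride, CC(C)N(C(C)C)C(Cl)=O
Why: O-carbamoylation does not touch the C–O stereocentre taken from the chiral pool.

Step 9
Reactants: 17 (R)-but-3-en-2-yl N,N-diisopropylcarbamate; 15 2-{(3E)-4-methyl-6-[(1R,2R,3R,4S)-1,3,4-trimethyl-7-oxabicyclo[2.2.1]heptan-2-yl]hex-3-en-1-yl}-4,4,5,5-tetramethyl-1,3,2-dioxaborolane
Product: 21 (3S,6E)-3,7-dimethyl-9-[(1R,2R,3R,4S)-1,3,4-trimethyl-7-oxabicyclo[2.2.1]heptan-2-yl]nona-1,6-dien-3-ol, via lithiated butenyl carbamate 18 (not isolated), via boronate complex 19 (not isolated), via tertiary boronic ester 20 (not isolated)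
Conditions: 17 (1.4 equiv), s-BuLi, TMEDA, Et2O, −78 °C; 15, −78 °C → rt; H2O2, NaOH, THF, 0 °C
Reagents that add atoms: hydrogen peroxide, OO
Why: Lithiation–borylation is stereospecific: deprotonation and borylation go with retention, the 1,2-metallate shift of the primary alkyl group displaces the carbamate with inversion, and the oxidation goes with retention, so the (R)-carbamate gives the (S)-tertiary allylic alcohol.

Step 10
Reactants: 21 (3S,6E)-3,7-dimethyl-9-[(1R,2R,3R,4S)-1,3,4-trimethyl-7-oxabicyclo[2.2.1]heptan-2-yl]nona-1,6-dien-3-ol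
Product: 23 (2R)-2-[(2S,5S)-5-ethenyl-5-methyloxolan-2-yl]-4-[(1R,2R,3R,4S)-1,3,4-trimethyl-7-oxabicyclo[2.2.1]heptan-2-yl]butan-2-ol, via epoxy alcohol 22 (not isolated)
Conditions: D-fructose-derived Shi ketone (30 mol %), KHSO5 (as 2KHSO5·KHSO4·K2SO4), K2CO3, Bu4NHSO4, MeCN/DMM/aq Na2B4O7 buffer, 0 °C; crude epoxide, KOt-Bu (20 mol %), THF, 40 °C
Reagents that add atoms: potassium peroxymonosulfate KHSO5, [K+].[O-]S(=O)(=O)OO
Why: Shi asymmetric epoxidation attacks only the electron-rich trisubstituted alkene and gives the (R,R)-epoxide under catalyst control, and the tertiary alkoxide then opens it 5-exo at the secondary carbon with inversion, which sets oxolane C-2 (S) trans to the vinyl group and leaves the carbinol carbon (R).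

Step 11
Reactants: 23 (2R)-2-[(2S,5S)-5-ethenyl-5-methyloxolan-2-yl]-4-[(1R,2R,3R,4S)-1,3,4-trimethyl-7-oxabicyclo[2.2.1]heptan-2-yl]butan-2-ol
Product: 27 dactylopyranoid (2S,3R,6S)-3-bromo-6-ethenyl-2,6-dimethyl-2-{2-[(1R,2R,3R,4S)-1,3,4-trimethyl-7-oxabicyclo[2.2.1]heptan-2-yl]ethyl}oxane, via alkoxyiminium bromide 24 (not isolated), via bicyclic oxonium bromide 25 (not isolated), via tertiary bromide 26 (not isolated)
Conditions: Me2C=C(Br)NMe2 (1.3 equiv), 2,6-di-tert-butylpyridine (0.3 equiv), CH2Cl2, −40 °C; ZnBr2 (15 mol %), −20 → 10 °C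
Reagents that add atoms: 1-bromo-N,N,2-trimethylprop-1-en-1-amine, CC(C)=C(Br)N(C)C
Why: Proposed new method: dehydroxybrominative oxolane-to-oxane ring expansion, in which the neutral α-bromoenamine turns the tertiary OH into an alkoxyiminium leaving group that the antiperiplanar ring oxygen expels (inversion at the future oxane C-2) to give a 1-oxoniabicyclo[3.1.0]hexane bromide; bromide return at the tertiary carbon gives only the tertiary bromide, which ZnBr2 re-ionises, whereas SN2 attack at the secondary carbon (inversion, Br equatorial and anti to the new C–O bond) reverts far more slowly, releases three- and five-ring strain and places oxygen on the tertiary and bromine on the secondary carbon, so the material drains to one 3-bromooxane diastereomer; the closest known reaction types are the Zn(OAc)2-mediated ring expansion of oxolanyl mesylates through bicyclic oxonium ions and the prolinol-to-3-halopiperidine expansion through aziridinium ions.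

## Compound list
1 | (E)-but-2-en-1-ol | C/C=C/CO | starting material
2 | (E)-but-2-en-1-yl N,N-diisopropylcarbamate | C/C=C/COC(=O)N(C(C)C)C(C)C | intermediate
3 | hexane-2,5-dione | CC(=O)CCC(C)=O | starting material
4 | (1R,2E)-1-(diisopropylcarbamoyloxy)but-2-enyllithium, (+)-sparteine complex | [Li][C@@H](OC(=O)N(C(C)C)C(C)C)/C=C/C | intermediate
5 | (1S,2E)-1-(diisopropylcarbamoyloxy)but-2-enyl(triisopropoxy)titanium | CC(C)O[Ti](OC(C)C)(OC(C)C)[C@H](OC(=O)N(C(C)C)C(C)C)/C=C/C | intermediate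
6 | (1Z,3R,4S)-4-hydroxy-3,4-dimethyl-7-oxooct-1-en-1-yl N,N-diisopropylcarbamate (in equilibrium with its cyclic hemiketal) | CC(C)N(C(C)C)C(=O)O/C=C\[C@@H](C)[C@](O)(C)CCC(C)=O | intermediate
7 | (2S)-2,5-dimethyl-2-[(2R,3Z)-4-(diisopropylcarbamoyloxy)but-3-en-2-yl]-3,4-dihydro-2H-furan-1-ium | CC1=[O+][C@@](C)(CC1)[C@H](C)/C=C\OC(=O)N(C(C)C)C(C)C | intermediate
8 | (1R,2R,3R,4S)-1,3,4-trimethyl-7-oxabicyclo[2.2.1]heptane-2-carbaldehyde | O=C[C@@H]1[C@@H](C)[C@]2(C)CC[C@@]1(C)O2 | intermediate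
9 | (1R,2R,3R,4S)-2-ethenyl-1,3,4-trimethyl-7-oxabicyclo[2.2.1]heptane | C=C[C@@H]1[C@@H](C)[C@]2(C)CC[C@@]1(C)O2 | intermediate
10 | 5-bromopent-2-yne | CC#CCCBr | starting material
11 | [(2E)-5-bromopent-2-en-2-yl](chloro)zirconocene | C/C(=C\CCBr)[Zr](Cl)(C1C=CC=C1)C1C=CC=C1 | intermediate
12 | (2E)-5-bromo-2-iodopent-2-ene | C/C(I)=C\CCBr | intermediate
13 | 9-{2-[(1R,2R,3R,4S)-1,3,4-trimethyl-7-oxabicyclo[2.2.1]heptan-2-yl]ethyl}-9-borabicyclo[3.3.1]nonane | C1CC2CCCC(C1)B2CC[C@@H]1[C@@H](C)[C@]2(C)CC[C@@]1(C)O2 | intermediate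
14 | (1R,2R,3R,4S)-2-[(3E)-6-bromo-3-methylhex-3-en-1-yl]-1,3,4-trimethyl-7-oxabicyclo[2.2.1]heptane | BrCC/C=C(\C)CC[C@@H]1[C@@H](C)[C@]2(C)CC[C@@]1(C)O2 | intermediate
15 | 2-{(3E)-4-methyl-6-[(1R,2R,3R,4S)-1,3,4-trimethyl-7-oxabicyclo[2.2.1]heptan-2-yl]hex-3-en-1-yl}-4,4,5,5-tetramethyl-1,3,2-dioxaborolane | CC1(C)OB(CC/C=C(\C)CC[C@@H]2[C@@H](C)[C@]3(C)CC[C@@]2(C)O3)OC1(C)C | intermediate
16 | (R)-but-3-en-2-ol | C=C[C@@H](C)O | starting material
17 | (R)-but-3-en-2-yl N,N-diisopropylcarbamate | C=C[C@@H](C)OC(=O)N(C(C)C)C(C)C | intermediate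
18 | (R)-2-(diisopropylcarbamoyloxy)but-3-en-2-yllithium | C=C[C@@]([Li])(C)OC(=O)N(C(C)C)C(C)C | intermediate
19 | lithium boronate complex of 18 and 15 (boron in place of lithium, retention) | C=C[C@@]([B-]1(CC/C=C(\C)CC[C@@H]2[C@@H](C)[C@]3(C)CC[C@@]2(C)O3)OC(C)(C)C(C)(C)O1)(C)OC(=O)N(C(C)C)C(C)C.[Li+] | intermediate
20 | 2-{(3R,6E)-3,7-dimethyl-9-[(1R,2R,3R,4S)-1,3,4-trimethyl-7-oxabicyclo[2.2.1]heptan-2-yl]nona-1,6-dien-3-yl}-4,4,5,5-tetramethyl-1,3,2-dioxaborolane | C=C[C@](B1OC(C)(C)C(C)(C)O1)(C)CC/C=C(\C)CC[C@@H]2[C@@H](C)[C@]3(C)CC[C@@]2(C)O3 | intermediate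
21 | (3S,6E)-3,7-dimethyl-9-[(1R,2R,3R,4S)-1,3,4-trimethyl-7-oxabicyclo[2.2.1]heptan-2-yl]nona-1,6-dien-3-ol | C=C[C@](O)(C)CC/C=C(\C)CC[C@@H]1[C@@H](C)[C@]2(C)CC[C@@]1(C)O2 | intermediate
22 | (3S)-3-methyl-5-[(2R,3R)-3-methyl-3-{2-[(1R,2R,3R,4S)-1,3,4-trimethyl-7-oxabicyclo[2.2.1]heptan-2-yl]ethyl}oxiran-2-yl]pent-1-en-3-ol | C=C[C@](O)(C)CC[C@H]1O[C@]1(C)CC[C@@H]1[C@@H](C)[C@]2(C)CC[C@@]1(C)O2 | intermediate
23 | (2R)-2-[(2S,5S)-5-ethenyl-5-methyloxolan-2-yl]-4-[(1R,2R,3R,4S)-1,3,4-trimethyl-7-oxabicyclo[2.2.1]heptan-2-yl]butan-2-ol | C=C[C@]1(C)CC[C@@H]([C@@](C)(CC[C@@H]2[C@@H](C)[C@]3(C)CC[C@@]2(C)O3)O)O1 | intermediate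
24 | O-(1-dimethyliminio-2-methylpropyl) derivative of 23, bromide salt | C=C[C@]1(C)CC[C@@H]([C@@](C)(CC[C@@H]2[C@@H](C)[C@]3(C)CC[C@@]2(C)O3)OC(C(C)C)=[N+](C)C)O1.[Br-] | intermediate
25 | 1-oxoniabicyclo[3.1.0]hexane bromide (ring oxygen bridges the former oxolane C-2 and the former carbinol carbon, the latter inverted) | C=C[C@]1(C)CC[C@@H]2[O+]1[C@@]2(C)CC[C@@H]1[C@@H](C)[C@]2(C)CC[C@@]1(C)O2.[Br-] | intermediate
26 | (2S,5S)-5-{(2R)-2-bromo-4-[(1R,2R,3R,4S)-1,3,4-trimethyl-7-oxabicyclo[2.2.1]heptan-2-yl]butan-2-yl}-2-ethenyl-2-methyloxolane | C=C[C@]1(C)CC[C@@H]([C@@](C)(CC[C@@H]2[C@@H](C)[C@]3(C)CC[C@@]2(C)O3)Br)O1 | intermediate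
27 | dactylopyranoid, (2S,3R,6S)-3-bromo-6-ethenyl-2,6-dimethyl-2-{2-[(1R,2R,3R,4S)-1,3,4-trimethyl-7-oxabicyclo[2.2.1]heptan-2-yl]ethyl}oxane | C=C[C@]1(C)CC[C@@H](Br)[C@](C)(CC[C@@H]2[C@@H](C)[C@]3(C)CC[C@@]2(C)O3)O1 | target

## Step count and risks
Total step count: 11.
Longest linear sequence: 9 (steps 1, 2, 3, 4, 6, 7, 9, 10, 11).

**Step 11 (the new ring expansion).**
- Risks: loss of a proton from the tertiary cation side of 25, stalling at 26, or ionisation of the tertiary allylic ether by ZnBr2.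
- The fallback sets out from 21 and comes back at 27. It is a direct 6-endo bromoetherification of the dienol with 2,4,4,6-tetrabromocyclohexa-2,5-dienone in MeNO2 at 0 °C, the established way to 3-bromo-2,2,6,6-tetrasubstituted oxanes.
- Anti addition to the E alkene still fixes the Br/C-2 relationship. Both alkene faces and the 5-exo mode react, however, so 27 has to be separated by HPLC in low yield. This fallback makes no new compound (F0).

**Step 3 (closure of the bridged ring by a weakly nucleophilic enol carbamate).**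
- The fallback sets out from 6 and comes back at 9, replacing steps 3 and 4.
- MeOH/PPTS closes 6 to the cyclic methyl ketal (1Z,3R)-3-[(2S)-5-methoxy-2,5-dimethyloxolan-2-yl]but-1-en-1-yl N,N-diisopropylcarbamate F1, which masks both the ketone and the OH.
- Kumada coupling with Me3SiCH2MgCl and Ni(acac)2 (5 mol %) in Et2O replaces the carbamoyloxy group with retention. It gives the allylsilane {(2Z,4R)-4-[(2S)-5-methoxy-2,5-dimethyloxolan-2-yl]pent-2-en-1-yl}trimethylsilane F2.
- BF3·OEt2 at −78 °C ionises the ketal, and the far more nucleophilic allylsilane closes by a Hosomi–Sakurai reaction directly to 9. No sensitive aldehyde is handled.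

**Step 2 (enantiomeric purity of the crystallised lithium complex and methyl versus alkyl discrimination at the ketone).**
- The fallback sets out from 3 and comes back at 9, replacing steps 1 to 4.
- Chiral-diol-catalysed crotylboration of 3 uses diisopropyl (E)-crotylboronate and 3,3'-dibromo-BINOL (15 mol %, the enantiomer that gives the anti 5S,6R adduct). It gives (5S,6R)-5-hydroxy-5,6-dimethyloct-7-en-2-one F3.
- MeOH/PPTS gives (2S)-2-[(2R)-but-3-en-2-yl]-5-methoxy-2,5-dimethyloxolane F4.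
- Cross-metathesis with allyltrimethylsilane (second-generation Grubbs catalyst) gives {(2E,4R)-4-[(2S)-5-methoxy-2,5-dimethyloxolan-2-yl]pent-2-en-1-yl}trimethylsilane F5.
- BF3·OEt2 then closes F5 to 9.

## Further compounds
F0 | step 11 | none | none
F1 | step 3 | (1Z,3R)-3-[(2S)-5-methoxy-2,5-dimethyloxolan-2-yl]but-1-en-1-yl N,N-diisopropylcarbamate (ketal epimers) | CC(C)N(C(C)C)C(=O)O/C=C\[C@@H](C)[C@]1(C)CCC(C)(OC)O1
F2 | step 3 | {(2Z,4R)-4-[(2S)-5-methoxy-2,5-dimethyloxolan-2-yl]pent-2-en-1-yl}trimethylsilane | C[Si](C)(C)C/C=C\[C@@H](C)[C@]1(C)CCC(C)(OC)O1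
F3 | step 2 | (5S,6R)-5-hydroxy-5,6-dimethyloct-7-en-2-one | C=C[C@@H](C)[C@](O)(C)CCC(C)=O
F4 | step 2 | (2S)-2-[(2R)-but-3-en-2-yl]-5-methoxy-2,5-dimethyloxolane (ketal epimers) | C=C[C@@H](C)[C@]1(C)CCC(C)(OC)O1
F5 | step 2 | {(2E,4R)-4-[(2S)-5-methoxy-2,5-dimethyloxolan-2-yl]pent-2-en-1-yl}trimethylsilane | C[Si](C)(C)C/C=C/[C@@H](C)[C@]1(C)CCC(C)(OC)O1
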